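About 0.0104 M is the number I leave you: it is c*, the dissolved target (target minus crystals) at which Sunday's run at 6.00 h shows its first crystals, and I read it as the solubility limit.

| flask | starting material | remark | time |
|---|---|---|---|
| Sunday's | 0.050 M | run made earlier |  |
| Wednesday's | 0.075 M | run made earlier |  |
| flask | 0.10 M |  | 30 h |

| run | time / h | target / % | crystals / % |
|---|---|---|---|
| Sunday's | 3.00 | 11.8 | 0 |
| Sunday's | 6.00 | 21.1 | 0.4 |
| Sunday's | 15.0 | 36.6 | 7.9 |
| Sunday's | 40.0 | 50.3 | 27.0 |
| Wednesday's | 5.00 | 18.6 | 0.6 |
| Wednesday's | 12.0 | 33.7 | 9.0 |
| Wednesday's | 25.0 | 45.5 | 25.3 |
| Wednesday's | 40.0 | 53.3 | 36.9 |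

(each reading ± 0.3 percentage points)

- target and crystals together at 30 h, in percent of the starting material charged
- concentration of target in solution at 30 h, in percent of saturation

- amounts and yields of target count crystals too
- given per volume of solution although it is solid: crystals
- on the list of suspects stand: starting material <-> isomer of the product; crystals <-> target; starting material <-> third isomer; starting material <-> target

The flask holds 0.10 M of starting material, so c* is 10.4 % of its charge. Sunday's run read 11.8 % of target at 3.00 h, already more than that share, so if percentages run alike before crystals appear, the flask crosses near that time. Wednesday's run, drawn straight between its readings, gives 48.1 % at 30 h. The flask crosses at a smaller share of its charge than Wednesday's, so I expect a little more than that when you come. Leave the crystals in, since the yield counts them.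

The forecast gives 50 % (48.5 % to 51.8 %) and 122 % of saturation, holding that “crystals shelter target from reversion”.

The flask gives 50.4 %, at 163 % of saturation, with crystals at 34.1 % of the starting material charged. Its dissolved target is 0.0163 M, or 1.58 times c*.

    starting material ⇌ isomer of the product (K = 3.09, k = 0.0223 /h)
    crystals ⇌ target, rate k2*(cs2 - [target]) while solid is left; crystals form when [target] > cs2 (solubility = 10.0 mM, k = 0.133 /h)
    starting material ⇌ third isomer (K = 1.60, k = 3.69 × 10⁻⁴ /h)
    starting material ⇌ target (K = 1.64, k = 0.0463 /h)

In a neighbouring flask, the same but with 0.025 M of starting material, c* is 41.6 % of the charge, so crystals should barely have begun at 30 h. That neighbouring flask gives 42.5 %, with crystals at 1.27 % of the starting material charged.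

The readings are calculated for substances that don't exist, and the scatter is random.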